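**Plan**

1. Retrosynthetic cuts: the C2–O bond and the C20–O bond with its δ-lactone (two late C–H hydroxylations), the C7 acid back to the aldehyde, then the C5–C6 bond of ring B. The last cut turns the gibberellane into an ent-kaurane (steviol) in which C6 and C7 are both ring carbons.
2. Forward: steviol 1 supplies rings A, C and D. C7 is hydroxylated and oxidised, a 19,6α-γ-lactone is closed, the ketone is reduced and mesylated, and hydroxide contracts ring B from six to five members (step 6). Oxidation to the acid, C20 hydroxylation with δ-lactonisation and 2β-hydroxylation finish the target.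
3. Enabling feature: on the trans-fused rings A/B the axial C19 carboxyl on C4 lies 1,3-diaxial to C6 on the α face. A lactone tether can therefore place an axial oxygen on C6 beside an equatorial sulfonate on C7. On the chair of ring B the C5–C6 bond is antiperiplanar to C7–O, and the alkoxide freed from the tether pushes C5 from C6 to C7; the old C6 leaves the ring as the formyl carbon.
4. Stereochemistry: C4, C5, C8, C9, C10 and C13 come from steviol. C6 is set by thermodynamic epimerisation of the aldehyde in the key step (both epimers converge). C2 is set by the 2-oxidase. The lactone geometry follows from the fixed cis relation of C19 and C20.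
5. Temporary helpers: the C7 oxygen (leaves as mesylate) and the 19,6-lactone (opened in step 6). No protecting groups are used.

Key step: step 6

Assumption: steviol is bought (it is also made in one step from the commercial sweetener stevioside); the three dioxygenases are used as clarified lysates of recombinant E. coli; α and β refer to the usual drawing of steviol and the gibberellins (C19 and C20 α; H-5 and H-9 β); compounds after the ring contraction are named as gibberell-16-enes on the skeleton of the natural gibberellins (C7 is the carbon on C6, C19 the carboxyl on C4, C20 the carbon on C10).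

**Route**

Step 1
Reactants: 1 steviol
Product: 2 7β-hydroxysteviol
Conditions: ent-kauranoid C7-hydroxylase (a non-haem iron 2-oxoglutarate-dependent dioxygenase, the panel hit that gives the 7β-alcohol), 2-oxoglutaric acid, FeSO4, L-ascorbic acid, air, KH2PO4/K2HPO4 buffer pH 7.5, 5% DMSO, 28 °C
Reagents that add atoms: dioxygen O=O
Why: Enzymatic C–H hydroxylation: dioxygenases of this family are known to hydroxylate the unactivated C7 methylene of ent-kauran-19-oic acids by hydrogen abstraction and oxygen rebound with retention, so with the selected enzyme oxygen should enter only at the axial 7β position of ring B; the new stereocentre is set by the active site and is removed again in step 2.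

Step 2
Reactants: 2 7β-hydroxysteviol
Product: 3 7-oxosteviol
Conditions: Dess–Martin periodinane, CH2Cl2, rt
Reagents that add atoms: none
Why: Dess–Martin oxidation of the only secondary alcohol should give the ketone under neutral conditions that leave the tertiary 13-OH, the acid and the exocyclic alkene alone; no stereocentre is formed.

Step 3
Reactants: 3 7-oxosteviol
Product: 6 13-hydroxy-7-oxokaurenolide (19,6α-lactone), via tris-TMS silyl enol ether 4 (not isolated), via 6β-bromo ketone 5 (not isolated)
Conditions: TMSOTf (3.3 equiv), Et3N, CH2Cl2, 0 °C; NBS, THF, −78 °C; Bu4NF, THF, 0 °C to rt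
Reagents that add atoms: none
Why: Silyl enol ether bromination followed by intramolecular SN2 lactonisation: the ketone can enolise only towards C6 because C8 is quaternary, NBS should attack the enol ether (far more nucleophilic than the 16-ene) from the open β face, and the fluoride-released C19 carboxylate, held 1,3-diaxially over C6 on the α face, should displace the α-keto bromide with inversion, which sets the axial 6α C–O bond (a 6α-bromide, if formed, would epimerise through the enol and be drained the same way).

Step 4
Reactants: 6 13-hydroxy-7-oxokaurenolide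
Product: 7 7α,13-dihydroxykaurenolide
Conditions: NaBH4, MeOH–THF, −20 °C
Reagents that add atoms: none
Why: Borohydride reduction of the α-acyloxy ketone should occur by axial attack on the β face of C7, past only H-5 and H-9 and anti to the axial C6–O bond (Felkin–Anh), which gives the equatorial 7α-alcohol cis to the lactone oxygen; the hindered lactone carbonyl is not reduced.

Step 5
Reactants: 7 7α,13-dihydroxykaurenolide
Product: 8 13-hydroxy-7α-mesyloxykaurenolide
Conditions: MsCl, pyridine, cat. DMAP, 0 °C to rt
Reagents that add atoms: methanesulfonyl chloride CS(=O)(=O)Cl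
Why: Sulfonylation with MsCl in pyridine should convert the secondary 7α-OH into the leaving group with retention at C7, while the tertiary bridgehead 13-OH, which reacts only under sulfene-forming or forcing conditions, stays free.

Step 6
Reactants: 8 13-hydroxy-7α-mesyloxykaurenolide
Product: 11 13-hydroxy-7-oxogibberell-16-en-19-oic acid (6β-formyl), via ring-opened hydroxy mesylate 9 (not isolated), via 6-epi aldehyde 10 (not isolated)
Conditions: 2 M KOH, H2O–t-BuOH, 70 °C, argon; then 1 M HCl to pH 3
Reagents that add atoms: potassium hydroxide [K+].[OH-]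
Why: Hydroxide opens the 19,6α-lactone to the C19 carboxylate and the axial 6α-alkoxide, whose lone pair pushes the C5–C6 bond onto C7 while the equatorial 7α-mesylate leaves, so that C5 becomes bonded to the former C7 (C6 of the gibberellane) and the former C6 leaves the ring as the formyl carbon C7. The closest known reaction type is the base-induced semipinacol ring contraction of cyclohexane-1,2-diol monosulfonates to cyclopentanecarbaldehydes, of the kind used on 7-sulfonyloxy-kaurenolides. Ring B is closed as a five-membered ring by a concerted 1,2-alkyl shift (ring contraction, the migrating C5 attacking C7 from the rear with inversion there) and not by cyclisation of a chain. C5 migrates with retention; the new stereocentre C6 should first carry the formyl group α (from the inversion at C7, compound 10) and is then epimerised through the enolate by the same base to the more stable 6β-formyl isomer, trans to the C4–C5 bond, so that both epimers converge on 11. The step needs C5–C6 migration ahead of epoxide closure, hydride shift, C8–C9 shift and elimination, and the cis 6α-O(axial)/7α-OMs(equatorial) pair on the rigid chair of ring B secures this: only ring bonds are antiperiplanar to C7–O, no rear-side O attack or anti β-hydrogen exists, and only the C5–C6 bond is driven by the alkoxide. The C19 carboxylate set free at the same time is the anchor for the δ-lactone of step 8.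

Step 7
Reactants: 11 13-hydroxy-7-oxogibberell-16-en-19-oic acid (6β-formyl)
Product: 12 13-hydroxygibberell-16-ene-7,19-dioic acid
Conditions: NaClO2, NaH2PO4, 2-methyl-2-butene, t-BuOH–H2O, rt
Reagents that add atoms: sodium chlorite [Na+].[O-]Cl=O
Why: Pinnick oxidation should convert the hindered aldehyde into the acid without epimerising C6, and 2-methyl-2-butene traps the hypochlorous acid before it can reach the 16-ene.

Step 8
Reactants: 12 13-hydroxygibberell-16-ene-7,19-dioic acid
Product: 14 13,20-dihydroxygibberell-16-ene-7,19-dioic acid 19,20-lactone, via 20-hydroxy diacid 13 (not isolated)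
Conditions: gibberellin 20-oxidase (2-oxoglutarate-dependent dioxygenase), 2-oxoglutaric acid, FeSO4, L-ascorbic acid, air, Tris·HCl buffer pH 7.0, 30 °C, stopped at partial conversion; then 1 M HCl to pH 3
Reagents that add atoms: dioxygen O=O
Why: Enzymatic C–H hydroxylation by a gibberellin 20-oxidase, for which 12 is the natural substrate: the C20 methyl group is hydroxylated and the 20-alcohol, 1,3-diaxial to the C19 carboxyl on ring A, closes the δ-lactone on acidification (the lactone should no longer be a substrate for further oxidation); no stereocentre is formed.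

Step 9
Reactants: 14 13,20-dihydroxygibberell-16-ene-7,19-dioic acid 19,20-lactone
Product: 15 2β,13,20-trihydroxygibberell-16-ene-7,19-dioic acid 19,20-lactone (the target gibberellin)
Conditions: C20-gibberellin 2-oxidase (class 3 gibberellin 2-oxidase, 2-oxoglutarate-dependent dioxygenase), 2-oxoglutaric acid, FeSO4, L-ascorbic acid, air, Tris·HCl buffer pH 7.5, 30 °C
Reagents that add atoms: dioxygen O=O
Why: Enzymatic C–H hydroxylation by a C20-gibberellin 2-oxidase: this class is known to hydroxylate the equatorial 2β C–H of C20-gibberellins by hydrogen abstraction and rebound with retention, a remote unactivated methylene that no small reagent would single out, and the active site sets the C2 stereocentre.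

**Compound list**

1 | steviol (ent-13-hydroxykaur-16-en-19-oic acid) | C=C1C[C@]23C[C@@]1(O)CC[C@H]2[C@]1(C)CCC[C@@](C)(C(=O)O)[C@H]1CC3 | starting material
2 | 7β-hydroxysteviol (7β,13-dihydroxy acid, 7-OH axial) | C=C1C[C@]23C[C@@]1(O)CC[C@H]2[C@]1(C)CCC[C@@](C)(C(=O)O)[C@H]1C[C@@H]3O | intermediate
3 | 7-oxosteviol (13-hydroxy-7-oxo acid) | C=C1C[C@]23C[C@@]1(O)CC[C@H]2[C@]1(C)CCC[C@@](C)(C(=O)O)[C@H]1CC3=O | intermediate
4 | trimethylsilyl 7,13-bis(trimethylsilyloxy)-ent-kaura-6,16-dien-19-oate | C=C1C[C@]23C[C@@]1(O[Si](C)(C)C)CC[C@H]2[C@]1(C)CCC[C@@](C)(C(=O)O[Si](C)(C)C)[C@H]1C=C3O[Si](C)(C)C | intermediate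
5 | trimethylsilyl 6β-bromo-7-oxo-13-(trimethylsilyloxy)-ent-kaur-16-en-19-oate | C=C1C[C@]23C[C@@]1(O[Si](C)(C)C)CC[C@H]2[C@]1(C)CCC[C@@](C)(C(=O)O[Si](C)(C)C)[C@H]1[C@H](Br)C3=O | intermediate
6 | 13-hydroxy-7-oxokaurenolide (19,6α-lactone, lactone O axial on C6) | C=C1C[C@]23C[C@@]1(O)CC[C@H]2[C@]1(C)CCC[C@@](C)(C(=O)O4)[C@H]1[C@@H]4C3=O | intermediate
7 | 7α,13-dihydroxykaurenolide (7-OH equatorial, cis to the lactone O) | C=C1C[C@]23C[C@@]1(O)CC[C@H]2[C@]1(C)CCC[C@@](C)(C(=O)O4)[C@H]1[C@@H]4[C@H]3O | intermediate
8 | 13-hydroxy-7α-mesyloxykaurenolide | C=C1C[C@]23C[C@@]1(O)CC[C@H]2[C@]1(C)CCC[C@@](C)(C(=O)O4)[C@H]1[C@@H]4[C@H]3OS(C)(=O)=O | intermediate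
9 | 6α,13-dihydroxy-7α-mesyloxy-ent-kaur-16-en-19-oic acid (potassium salt in the flask) | C=C1C[C@]23C[C@@]1(O)CC[C@H]2[C@]1(C)CCC[C@@](C)(C(=O)O)[C@H]1[C@@H](O)[C@H]3OS(C)(=O)=O | intermediate
10 | 6-epi-13-hydroxy-7-oxogibberell-16-en-19-oic acid (6α-formyl) | C=C1C[C@]23C[C@@]1(O)CC[C@H]2[C@]1(C)CCC[C@@](C)(C(=O)O)[C@H]1[C@H]3C=O | intermediate
11 | 13-hydroxy-7-oxogibberell-16-en-19-oic acid (6β-formyl, H-6 α) | C=C1C[C@]23C[C@@]1(O)CC[C@H]2[C@]1(C)CCC[C@@](C)(C(=O)O)[C@H]1[C@@H]3C=O | intermediate
12 | 13-hydroxygibberell-16-ene-7,19-dioic acid (6β-carboxyl, C20 methyl) | C=C1C[C@]23C[C@@]1(O)CC[C@H]2[C@]1(C)CCC[C@@](C)(C(=O)O)[C@H]1[C@@H]3C(=O)O | intermediate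
13 | 13,20-dihydroxygibberell-16-ene-7,19-dioic acid (open form of 14) | C=C1C[C@]23C[C@@]1(O)CC[C@H]2[C@]1(CO)CCC[C@@](C)(C(=O)O)[C@H]1[C@@H]3C(=O)O | intermediate
14 | 13,20-dihydroxygibberell-16-ene-7,19-dioic acid 19,20-lactone | C=C1C[C@]23C[C@@]1(O)CC[C@H]2[C@]12COC(=O)[C@](C)(CCC1)[C@H]2[C@@H]3C(=O)O | intermediate
15 | 2β,13,20-trihydroxygibberell-16-ene-7,19-dioic acid 19,20-lactone (the target gibberellin, 2β-hydroxy derivative of 14) | C=C1C[C@]23C[C@@]1(O)CC[C@H]2[C@]12COC(=O)[C@](C)(C[C@@H](O)C1)[C@H]2[C@@H]3C(=O)O | target

Total step count: 9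
Longest linear sequence: 9 steps (1 to 15)

**Steps most likely to fail**

1. Step 9. The lactone form of 14 may not be recognised by an enzyme whose documented substrates carry a C20 methyl group (no turnover), or the new carbinol may be oxidised further to the 2-ketone. Fallback: the two tailoring hydroxylations are run in the reverse order, setting out from 12. The C20-gibberellin 2-oxidase is applied first to 12, its documented type of substrate, to give 2β,13-dihydroxygibberell-16-ene-7,19-dioic acid F1. The gibberellin 20-oxidase then hydroxylates C20 of F1 to the open form 2β,13,20-trihydroxygibberell-16-ene-7,19-dioic acid F2, and acidification to pH 3 closes the δ-lactone, which returns to the route at 15.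

2. Step 8. Oxidation at C20 may run on past the alcohol level (to the aldehyde and to loss of C20) before the alcohol is released and lactonised. Fallback: setting out from 12, the 20-oxidase is allowed to run deliberately to the aldehyde level, 13-hydroxy-20-oxogibberell-16-ene-7,19-dioic acid F3, where this enzyme class stalls. F3 is then reduced chemically with NaBH4 in MeOH at 0 °C to the alcohol 13, and acidification returns to the route at 14.

3. Step 6. Hydroxide may attack the sulfonate at sulfur (loss of the leaving group) before the hindered lactone opens, or the aldehyde may decay under hot base. Fallback: ring B is contracted by a Wolff rearrangement instead, setting out from 3. Esterification with TMSCHN2 gives methyl 13-hydroxy-7-oxo-ent-kaur-16-en-19-oate F4. Direct diazo transfer at C6, the only enolisable position (2,4,6-triisopropylbenzenesulfonyl azide, KOH, Bu4NBr, 18-crown-6), gives methyl 6-diazo-13-hydroxy-7-oxo-ent-kaur-16-en-19-oate F5. Irradiation at 300 nm in MeOH gives, through the ring-contracted ketene F6, the kinetic dimethyl 6-epi-13-hydroxygibberell-16-ene-7,19-dioate F7 together with dimethyl 13-hydroxygibberell-16-ene-7,19-dioate F8, and NaOMe in MeOH converts F7 into F8. n-PrSLi in HMPA cleaves both methyl esters and returns to the route at 12.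

**Further compounds**

F1 | step 9 | 2β,13-dihydroxygibberell-16-ene-7,19-dioic acid (2β-hydroxy derivative of 12) | C=C1C[C@]23C[C@@]1(O)CC[C@H]2[C@]1(C)C[C@H](O)C[C@@](C)(C(=O)O)[C@H]1[C@@H]3C(=O)O
F2 | step 9 | 2β,13,20-trihydroxygibberell-16-ene-7,19-dioic acid (open form of 15) | C=C1C[C@]23C[C@@]1(O)CC[C@H]2[C@]1(CO)C[C@H](O)C[C@@](C)(C(=O)O)[C@H]1[C@@H]3C(=O)O
F3 | step 8 | 13-hydroxy-20-oxogibberell-16-ene-7,19-dioic acid (open 20-aldehyde form) | C=C1C[C@]23C[C@@]1(O)CC[C@H]2[C@]1(C=O)CCC[C@@](C)(C(=O)O)[C@H]1[C@@H]3C(=O)O
F4 | step 6 | methyl 13-hydroxy-7-oxo-ent-kaur-16-en-19-oate | C=C1C[C@]23C[C@@]1(O)CC[C@H]2[C@]1(C)CCC[C@@](C)(C(=O)OC)[C@H]1CC3=O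
F5 | step 6 | methyl 6-diazo-13-hydroxy-7-oxo-ent-kaur-16-en-19-oate | C=C1C[C@]23C[C@@]1(O)CC[C@H]2[C@]1(C)CCC[C@@](C)(C(=O)OC)[C@H]1C(=[N+]=[N-])C3=O
F6 | step 6 | ring-contracted ketene from F5 | C=C1C[C@]23C[C@@]1(O)CC[C@H]2[C@]1(C)CCC[C@@](C)(C(=O)OC)[C@H]1C3=C=O
F7 | step 6 | dimethyl 6-epi-13-hydroxygibberell-16-ene-7,19-dioate | C=C1C[C@]23C[C@@]1(O)CC[C@H]2[C@]1(C)CCC[C@@](C)(C(=O)OC)[C@H]1[C@H]3C(=O)OC
F8 | step 6 | dimethyl 13-hydroxygibberell-16-ene-7,19-dioate | C=C1C[C@]23C[C@@]1(O)CC[C@H]2[C@]1(C)CCC[C@@](C)(C(=O)OC)[C@H]1[C@@H]3C(=O)OC
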